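All runs were generated by integration with constants of no real substance.

At late times the theta run had stopped short of its reagent: target stood flat near 32.0% of the starting material, which is 0.0800 M against 0.13 M of reagent charged.

| flask | starting material | reagent | protic impurity | free catalyst | remark | time |
|---|---|---|---|---|---|---|
| alpha | 0.25 M | 0.087 M | 0.050 M | 0.25 mM | run made earlier |  |
| theta | 0.25 M | 0.13 M | 0.050 M | 0.25 mM | run made earlier |  |
| zeta | 0.25 M | 0.175 M | 0.025 M | 0.25 mM | run made earlier |  |
| flask | 0.25 M | 0.175 M | 0.0500 M | 0.25 mM |  | 20 h |

| run | time / h | side product / % | target / % |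
|---|---|---|---|
| alpha | 2.00 | 2.7 | 8.3 |
| alpha | 3.00 | 3.1 | 13.1 |
| alpha | 4.00 | 4.5 | 16.4 |
| alpha | 6.00 | 3.8 | 20.1 |
| alpha | 10.0 | 4.6 | 22.3 |
| alpha | 15.0 | 3.3 | 22.2 |
| alpha | 25.0 | 4.3 | 22.1 |
| theta | 3.00 | 3.6 | 16.6 |
| theta | 6.00 | 4.0 | 27.0 |
| theta | 10.0 | 3.4 | 30.5 |
| theta | 15.0 | 2.4 | 31.3 |
| theta | 20.0 | 3.9 | 31.8 |
| theta | 25.0 | 3.2 | 32.0 |
| zeta | 2.00 | 2.8 | 13.0 |
| zeta | 4.00 | 3.9 | 23.2 |
| zeta | 6.00 | 3.7 | 31.5 |
| zeta | 12.0 | 3.3 | 39.1 |
| zeta | 25.0 | 4.0 | 42.7 |

(scatter of a reading: 0.5 percentage points)

- a species is counted by the starting material in it: one side product counts as two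

- share of side product in side product plus target at 40 min
- share of side product in side product plus target at 4.0 h
- share of side product in side product plus target at 20 h
- which of side product and target there is more of at 20 h

I called the remainder whatever was neither target nor side product, both read as percent of the starting material charged. A flat target beside reagent and remainder read to me as a balance, so I formed the mass-action quotient c(target)/(c(reagent)·c(remainder)) from the last readings. It read 9.46 M⁻¹ in the alpha run and 9.88 M⁻¹ in the theta run. The zeta run, with half their protic impurity, read 11.7 M⁻¹. The flask has the impurity of the first two, so I carried their mean, the closing quotient 9.67 M⁻¹. The last side product readings averaged 3.83% over the runs, which in the flask leaves 0.240 M to share between target and remainder.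

In the flask, target over reagent left must equal the quotient times the remainder. In one extreme, reagent is the limiting reagent and is wholly taken, giving 70.0% target; but then the ratio is unbounded while quotient times remainder stays finite, so the flask must lie below that. In the symmetric extreme, target equals reagent left at 35.0%. That needs a remainder of 0.103 M, but the remainder there is larger, at 0.153 M, so the flask must lie above it. Solving between them gave me 40.2% target and a share of 8.70%.

The forecast, on the ground that “Final target tracks reagent”, gave shares of 33%, 11.5% and 8%, a plateau near 43 %, and target in the lead.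

The flask gave shares of 28.4%, 12.4% and 7.86%, with 40.9% target against 3.49% side product at 20 h.

starting material + free catalyst → free catalyst + open intermediate (k = 72.0 M⁻¹ min⁻¹); free catalyst + open intermediate ⇌ catalyst intermediate (K = 5.90 M⁻¹, k = 11.0 M⁻¹ min⁻¹); reagent + catalyst intermediate ⇌ free catalyst + target (K = 1.90, k = 82.0 M⁻¹ min⁻¹); starting material + open intermediate → side product (k = 0.00280 M⁻¹ min⁻¹); starting material + protic impurity → quenched substrate (k = 0.0190 M⁻¹ min⁻¹) At that time 41.6% of the reagent charge stood beside 50.8% of the starting material as open intermediate. The closing quotient of this flask came to 10.1 M⁻¹. For the same flask with 0.30 M of reagent, 9.67 M⁻¹ gives 57.8% target, and that flask holds 57.2% at 20.0 h.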